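## Retrosynthetic overview

1. 24 ⇐ 22/23: acid-mediated isomerisation of a spiro-γ-lactone carrying a cis-γ-keto-enoate; the butenolide, dioxolane and oxane rings of the orthoester cage form last.
2. 21 ⇐ 10 + 17: SmI2 ketyl (polarity-reversed C7) adds to the methacrylate CH2 (C8); the Sm(III) enolate born at C9 then forms C9–C10 in the same flask by ester-enolate Claisen/SN2′, and the spiro-γ-lactone closes.
3. 10 ⇐ (R)-carvone: formylation/Michael/reduction builds the C6 spiro-δ-lactone; an O2-derived peroxide tether sets C3–O, C5′–O and C2.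
4. 17 ⇐ methyl but-2-ynoate + methacrolein (vinylalumination), Sharpless kinetic resolution, methacryloylation.
5. Ring order: ring A (chiral pool) → δ-lactone → temporary 1,2-dioxane → spiro-γ-lactone → cage.

Assumption: Sm- and Al-bound intermediates are listed as their neutral protonated forms, 23 is a C14 epimer mixture, and locants are those of the target (ring A = C2–C7, C5′ = CMe2, C8 = CH2, C9 = C(Me), C10 = CH(Me), C11–C12 = lactone CH–C=O, C14 = ketal C, C16 = orthoester C, C18 = CH–O).

## Route

Step 1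
Reactants: 1 (R)-(–)-carvone; 2 ethyl formate
Product: 3 (5S,6Z)-6-(hydroxymethylidene)-2-methyl-5-(prop-1-en-2-yl)cyclohex-2-en-1-one (enol of 6-formylcarvone; C5 spatially unchanged)
Conditions: NaH, HCO2Et, cat. EtOH, THF, 0 °C → rt; aq. HCl
Reagents that add atoms: none
Why: Crossed Claisen (α′-formylation) at C6, the only enolisable α-position of the enone, driven by formation of the stabilised β-keto-aldehyde enolate; no new stereocentre.

Step 2
Reactants: 3; 4 methyl acrylate
Product: 5 methyl 3-[(1S,6S)-1-formyl-3-methyl-2-oxo-6-(prop-1-en-2-yl)cyclohex-3-en-1-yl]propanoate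
Conditions: DBU (10 mol %), MeCN, 0 °C → rt
Reagents that add atoms: none
Why: Base-catalysed Michael addition of the 1,3-dicarbonyl enolate, in which the acrylate approaches C6 anti to the adjacent isopropenyl group (propanoate arm trans, formyl cis to isopropenyl), while the soft catalytic conditions avoid the double-Michael pathway of carvone lithium dienolates.

Step 3
Reactants: 5
Product: 7 (6S,11S)-8-methyl-11-(prop-1-en-2-yl)-2-oxaspiro[5.5]undec-8-ene-3,7-dione, via hydroxy ester 6 (not isolated)
Conditions: NaBH4 (0.35 equiv), MeOH–CH2Cl2, −78 °C; then TsOH·H2O (cat.), CH2Cl2, rt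
Reagents that add atoms: none
Why: Chemoselective low-temperature borohydride reduction of the aldehyde beside the conjugated α-quaternary ketone, then acid-catalysed δ-lactonisation of the hydroxy ester; no stereocentre is touched.

Step 4
Reactants: 7
Product: 8 (6S,11R)-8-methyl-11-[2-(triethylsilylperoxy)propan-2-yl]-2-oxaspiro[5.5]undec-8-ene-3,7-dione
Conditions: Co(thd)2 (5 mol %), O2 (1 atm), Et3SiH, ClCH2CH2Cl, rt
Reagents that add atoms: dioxygen O=O; triethylsilane CC[SiH](CC)CC
Why: Isayama–Mukaiyama cobalt-catalysed Markovnikov hydroperoxysilylation (metal-hydride HAT), which prefers the electron-rich 1,1-disubstituted alkene over the hindered electron-poor enone; no new stereocentre.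

Step 5
Reactants: 8
Product: 10 (1S,5R,6S,8S)-4,4,8-trimethylspiro[2,3-dioxabicyclo[3.3.1]nonane-6,3'-oxane]-6',7-dione, via hydroperoxide 9 (not isolated)
Conditions: HF·pyridine, THF, 0 °C; then Et3N (0.3 equiv), CF3CH2OH, rt
Reagents that add atoms: none
Why: Desilylation then amine-catalysed intramolecular peroxy-Michael addition (the reaction used for yingzhaosu-type 2,3-dioxabicyclo[3.3.1]nonanes): the tethered hydroperoxide can reach C3 only on the face of the C5 substituent (C3–O cis to it, 3S), and reversible enolate protonation in the locked chair puts the C2 methyl equatorial, cis to C3–O (2S).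

Step 6
Reactants: 11 methyl but-2-ynoate; 12 methacrolein
Product: 14 methyl (2Z)-2-(1-hydroxy-2-methylprop-2-en-1-yl)but-2-enoate (racemic), via vinylalane 13 (not isolated)
Conditions: DIBAL-H, NMO, THF, 0 °C; then 12, 0 °C → rt; Rochelle salt
Reagents that add atoms: none
Why: Vinylalumination: syn-hydroalumination of the ynoate gives the α-aluminio enoate, whose 1,2-addition to the enal gives the Morita–Baylis–Hillman-type alcohol with the β-methyl cis to CO2Me (Z); racemic at C18.

Step 7
Reactants: 14
Product: 15 methyl (2Z)-2-[(1R)-1-hydroxy-2-methylprop-2-en-1-yl]but-2-enoate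
Conditions: Ti(OiPr)4, D-(−)-DIPT, t-BuOOH (0.6 equiv), 4 Å MS, CH2Cl2, −20 °C, about 55% conversion
Reagents that add atoms: none
Why: Sharpless kinetic resolution: with D-(−)-tartrate the (S)-alcohol is epoxidised at its isopropenyl group much faster (oxygen delivered to the face bearing the carbinol H), so (R)-15 is recovered.

Step 8
Reactants: 15; 16 methacryloyl chloride
Product: 17 methyl (2Z)-2-[(1R)-2-methyl-1-(2-methylprop-2-enoyloxy)prop-2-en-1-yl]but-2-enoate
Conditions: i-Pr2NEt, CH2Cl2, −20 → 0 °C (no DMAP)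
Reagents that add atoms: none
Why: O-acylation of the secondary allylic alcohol with a non-nucleophilic base, avoiding Lewis-base SN2′ scrambling of the MBH-type ester; the stereocentre is untouched.

Step 9
Reactants: 10; 17
Product: 21 spiro-γ-lactone dienoate (2S,3S,5R,6S,7S,9R,10R,11Z; target locants): target ring A and δ-lactone; C7 spiro-fused to an α-methyl-γ-butyrolactone (O19–C16=O) whose C9 bears C10H(CH3)–C11(CO2Me)=C18H–C14(CH3)=CH2, via keto diol 18 (not isolated), via samarium enolate 19 (not isolated), via hydroxy acid 20 (not isolated)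
Conditions: SmI2 (5 equiv, 0.1 M), 17 (1.5 equiv), THF, −78 → −20 °C, no proton source; 1 M HCl; PPTS, CH2Cl2, rt
Reagents that add atoms: none
Why: Proposed new method: SmI2 first cleaves the O–O bond (giving the C3/C5′ Sm(III) alkoxides of 18, no free OH) and then reduces the C7 ketone to a ketyl, a polarity-reversed carbonyl carbon that adds to the methacrylate CH2 of 17 (ketyl–olefin coupling, the methacrylate serving as a β-acyl-anion/homoenolate equivalent) from the face anti to the syn-axial C3–O and C5–CMe2O groups that chelate the ketyl samarium (7S); the α-ester radical is reduced to the chelation-defined Sm(III) enolate 19 (C8 cis to O–Sm), which C-allylates itself through a chair six-membered ester-enolate Claisen/intramolecular SN2′ transition state onto the activated MBH-type enoate (C18 isopropenyl and C10 methyl equatorial, C9 methyl axial), transferring the C18 chirality to C9 and C10 and giving the 11Z dienoate acid 20, which lactonises on acidic work-up; closest known reactions are SmI2 ketone–acrylate spirolactonisations, SmI2 radical–enolate cascades and reductive or conjugate-addition-triggered Ireland–Claisen rearrangements of allyl acrylates.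

Step 10
Reactants: 21
Product: 22 keto enoate (2S,3S,5R,6S,7S,9R,10R,11Z): as 21 but with the side chain C10H(CH3)–C11(CO2Me)=C18H–C14(=O)CH3
Conditions: O3, CH2Cl2–MeOH, −78 °C (Sudan III end-point); Me2S
Reagents that add atoms: ozone [O-][O+]=O
Why: Chemoselective ozonolysis of the terminal, more electron-rich alkene of the dienoate (the ester-conjugated C11=C18 bond is deactivated), unmasking the C14 methyl ketone cis to the ester.

Step 11
Reactants: 22
Product: 24 chermebilaene B, via hydroxybutenolide 23 (not isolated)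
Conditions: 1 M HCl–THF (1:4), rt; then CSA (20 mol %), 4 Å MS, PhMe, 40 °C
Reagents that add atoms: water O
Why: Proposed new method: aqueous acid converts the cis-γ-keto methyl ester into the pseudo-acid 23 (an isomer of the target), and under dehydrating acid the C16 lactone carbonyl oxygen adds to the butenolide β-carbon C18 (six-membered oxa-Michael) while the C14 hemiketal hydroxyl captures the resulting dialkoxycarbenium ion at C16 and C11 is protonated, so that C11, C14, C16 and C18 are set under thermodynamic control by the cis-fused cage compatible with the fixed C9/C10 centres; closest known reactions are acid-catalysed orthoester formation from lactone/diol pairs, ring–chain tautomerism of cis-β-acylacrylic acids and hemiacetal-tethered oxa-Michael additions.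

## Compound list

1 | (R)-(–)-carvone, (5R)-2-methyl-5-(prop-1-en-2-yl)cyclohex-2-en-1-one | CC1=CC[C@@H](C(C)=C)CC1=O | starting material
2 | ethyl formate | CCOC=O | starting material
3 | (5S,6Z)-6-(hydroxymethylidene)-2-methyl-5-(prop-1-en-2-yl)cyclohex-2-en-1-one | CC1=CC[C@@H](C(C)=C)/C(=C/O)C1=O | intermediate
4 | methyl acrylate | C=CC(=O)OC | starting material
5 | methyl 3-[(1S,6S)-1-formyl-3-methyl-2-oxo-6-(prop-1-en-2-yl)cyclohex-3-en-1-yl]propanoate | CC1=CC[C@@H](C(C)=C)[C@](C=O)(CCC(=O)OC)C1=O | intermediate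
6 | methyl 3-[(1S,6S)-1-(hydroxymethyl)-3-methyl-2-oxo-6-(prop-1-en-2-yl)cyclohex-3-en-1-yl]propanoate (not isolated) | CC1=CC[C@@H](C(C)=C)[C@](CO)(CCC(=O)OC)C1=O | intermediate
7 | (6S,11S)-8-methyl-11-(prop-1-en-2-yl)-2-oxaspiro[5.5]undec-8-ene-3,7-dione | CC1=CC[C@@H](C(C)=C)[C@]2(CCC(=O)OC2)C1=O | intermediate
8 | (6S,11R)-8-methyl-11-[2-(triethylsilylperoxy)propan-2-yl]-2-oxaspiro[5.5]undec-8-ene-3,7-dione | CC1=CC[C@@H](C(C)(C)OO[Si](CC)(CC)CC)[C@]2(CCC(=O)OC2)C1=O | intermediate
9 | (6S,11R)-11-(2-hydroperoxypropan-2-yl)-8-methyl-2-oxaspiro[5.5]undec-8-ene-3,7-dione (not isolated) | CC1=CC[C@@H](C(C)(C)OO)[C@]2(CCC(=O)OC2)C1=O | intermediate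
10 | (1S,5R,6S,8S)-4,4,8-trimethylspiro[2,3-dioxabicyclo[3.3.1]nonane-6,3'-oxane]-6',7-dione (O–O bridge from C3 to C5′, C2 methyl cis to C3–O) | C[C@H]1[C@@H]3C[C@@H](C(C)(C)OO3)[C@]2(CCC(=O)OC2)C1=O | intermediate
11 | methyl but-2-ynoate | CC#CC(=O)OC | starting material
12 | methacrolein | CC(=C)C=O | starting material
13 | methyl (2E)-2-[bis(2-methylpropyl)alumanyl]but-2-enoate, NMO-complexed (not isolated) | C/C=C(/[Al](CC(C)C)CC(C)C)C(=O)OC | intermediate
14 | methyl (2Z)-2-(1-hydroxy-2-methylprop-2-en-1-yl)but-2-enoate, racemic | C/C=C(/C(O)C(C)=C)C(=O)OC | intermediate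
15 | methyl (2Z)-2-[(1R)-1-hydroxy-2-methylprop-2-en-1-yl]but-2-enoate | C/C=C(/[C@H](O)C(C)=C)C(=O)OC | intermediate
16 | methacryloyl chloride | CC(=C)C(Cl)=O | starting material
17 | methyl (2Z)-2-[(1R)-2-methyl-1-(2-methylprop-2-enoyloxy)prop-2-en-1-yl]but-2-enoate | C/C=C(/[C@H](OC(=O)C(C)=C)C(C)=C)C(=O)OC | intermediate
18 | (6S,8S,9S,11R)-9-hydroxy-11-(2-hydroxypropan-2-yl)-8-methyl-2-oxaspiro[5.5]undecane-3,7-dione, present as its bis-Sm(III) alkoxide (not isolated) | C[C@H]1[C@@H](O)C[C@@H](C(C)(C)O)[C@]2(CCC(=O)OC2)C1=O | intermediate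
19 | Sm(III) ketene-acetal enolate of the C7–C8 coupled ester, drawn as the free enol (2S,3S,5R,6S,7S,18R; C8 cis to the enol O) (not isolated) | C[C@H]1[C@@H](O)C[C@@H](C(C)(C)O)[C@]2(CCC(=O)OC2)[C@]1(O)C/C(C)=C(\O)O[C@@H](/C(=C/C)C(=O)OC)C(C)=C | intermediate
20 | hydroxy acid (2S,3S,5R,6S,7S,9R,10R,11Z): C7–OH, C9(CH3)(CO2H) bearing C10H(CH3)–C11(CO2Me)=C18H–C14(CH3)=CH2 (not isolated) | C[C@H]1[C@@H](O)C[C@@H](C(C)(C)O)[C@]2(CCC(=O)OC2)[C@]1(O)C[C@](C)([C@@H](C)/C(C(=O)OC)=C/C(C)=C)C(=O)O | intermediate
21 | spiro-γ-lactone dienoate (2S,3S,5R,6S,7S,9R,10R,11Z) | C[C@H]1[C@@H](O)C[C@@H](C(C)(C)O)[C@]2(CCC(=O)OC2)[C@]12C[C@](C)([C@@H](C)/C(C(=O)OC)=C/C(C)=C)C(=O)O2 | intermediate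
22 | spiro-γ-lactone cis-γ-keto enoate (2S,3S,5R,6S,7S,9R,10R,11Z) | C[C@H]1[C@@H](O)C[C@@H](C(C)(C)O)[C@]2(CCC(=O)OC2)[C@]12C[C@](C)([C@@H](C)/C(C(=O)OC)=C/C(C)=O)C(=O)O2 | intermediate
23 | spiro-γ-lactone 5-hydroxy-5-methylbutenolide (pseudo-acid, C14 epimers; 2S,3S,5R,6S,7S,9R,10R) (not isolated) | C[C@H]1[C@@H](O)C[C@@H](C(C)(C)O)[C@]2(CCC(=O)OC2)[C@]12C[C@](C)([C@@H](C)C3=CC(C)(O)OC3=O)C(=O)O2 | intermediate
24 | chermebilaene B | C[C@H]1[C@@H](O)C[C@@H](C(C)(C)O)[C@]2(CCC(=O)OC2)[C@]12C[C@]1(C)[C@@H](C)[C@H]3C(=O)O[C@@]4(C)O[C@@]1(O[C@@H]34)O2 | target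

## Step count and risk

Total step count: 11. Longest linear sequence: 8 steps (1–5, 9–11); steps 6–8 make the coupling partner.

Three steps most likely to fail:

Step 9 (the Sm(III) enolate may be protonated, collapse to a ketene, have the wrong geometry, or rearrange through the isopropenyl terminus).

Step 11 (the conjugate O-addition that re-oxygenates C18 may not be favourable under cage-forming conditions). The fallback installs the C18 oxygen explicitly and sets out from 22. Acid-catalysed isomerisation in methanol (CSA, MeOH) gives the 5-methoxybutenolide pseudo-ester F1. Copper-catalysed conjugate borylation (CuCl, NaOt-Bu, Josiphos-type ligand for catalyst control at C18, B2pin2, MeOH–THF) gives the β-boryl lactone F2, and NaBO3 oxidation gives the β-hydroxy-γ-methoxy lactone F3. CSA in toluene over 4 Å MS then closes the orthoester by attack of the C18 hydroxyl on the C16 lactone and exchange of the C14 methoxy group, coming back to the route at 24.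

Step 4 (cobalt-hydride HAT may also attack the enone). The fallback introduces the peroxide by ionic chemistry and sets out from 7. Markovnikov hydration (40% aq. H2SO4–THF, 0 °C, the classical carvone-hydrate conditions) gives the tertiary alcohol F4, and SN1 perhydrolysis (50% H2O2, cat. H2SO4, Et2O, 0 °C) converts it into the hydroperoxide, coming back to the route at 9, which is cyclised as in step 5.

Further compounds
F1 | step 11 | spiro-γ-lactone 5-methoxy-5-methylbutenolide (pseudo-ester of 22, C14 epimers) | C[C@H]1[C@@H](O)C[C@@H](C(C)(C)O)[C@]2(CCC(=O)OC2)[C@]12C[C@](C)([C@@H](C)C3=CC(C)(OC)OC3=O)C(=O)O2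
F2 | step 11 | C18-pinacolboryl γ-methoxy-γ-lactone (C11 and C14 epimers) | C[C@H]1[C@@H](O)C[C@@H](C(C)(C)O)[C@]2(CCC(=O)OC2)[C@]12C[C@](C)([C@@H](C)C3C(=O)OC(C)(OC)[C@H]3B4OC(C)(C)C(C)(C)O4)C(=O)O2
F3 | step 11 | C18-hydroxy γ-methoxy-γ-lactone (C11 and C14 epimers) | C[C@H]1[C@@H](O)C[C@@H](C(C)(C)O)[C@]2(CCC(=O)OC2)[C@]12C[C@](C)([C@@H](C)C3C(=O)OC(C)(OC)[C@H]3O)C(=O)O2
F4 | step 4 | (6S,11R)-11-(2-hydroxypropan-2-yl)-8-methyl-2-oxaspiro[5.5]undec-8-ene-3,7-dione | CC1=CC[C@@H](C(C)(C)O)[C@]2(CCC(=O)OC2)C1=O
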